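**Retrosynthetic overview**
- Feature: each ring C is a benzene with oxygen at C1 (to ring B), OH at C2 and C6, and H at C3 and C5. Its C4 oxygen is also the C3 oxygen of biphenyl ring D. On ring D this oxygen lies between two oxygenated carbons, so it is a poor partner for aryl–oxygen coupling.
- Late disconnections: the nineteen O–methyl bonds; the ring A–O bond (ring B phenol plus 3,5-dimethoxybenzyne); ring B C1–OH back to C1–CHO (Baeyer–Villiger); both ring B–O–ring C bonds (double SNAr on 2,6-difluoro-4-methoxybenzaldehyde).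
- Ring C is built below the ring D oxygen rather than coupled to it. Cutting C2–C3 and C5–C6 gives 1,3-dimethoxyacetone (C6–C1–C2) and a 2-aryloxy-3-(dimethylamino)acrolein (C3–C4–C5). The C4–O bond of the acrolein comes from O-alkylation of the ring D phenol at a primary carbon.
- The D–E phenol comes from oxidative dimerisation of 1,3,5-trimethoxybenzene, monoformylation and Baeyer–Villiger oxidation.
- Ring order: rings E, D, B and A are bought as arenes. Ring C is the only ring formed, and one batch serves both arms. Assembly runs E–D, then C, then B, then A.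

Key step: step 7

Remark: ring E carries identical ortho groups, so neither D–E axis is stereogenic and the target has no stereochemical element. The only geometric descriptor in the route is the C=C bond of the aminoacrolein.

**Step 1**
Reactants: 1 1,3,5-trimethoxybenzene (2 equiv)
Product: 2 2,2',4,4',6,6'-hexamethoxybiphenyl
Conditions: FeCl3 (1 equiv per arene), CH2Cl2, 0 °C to rt; MeOH quench
Reagents that add atoms: none
Why: Oxidative (Scholl-type) dehydrodimerisation, in which FeCl3 oxidises the electron-rich arene to a radical cation that a second arene traps, and the three free positions are equivalent so only one biaryl can form.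

**Step 2**
Reactants: 2 2,2',4,4',6,6'-hexamethoxybiphenyl
Product: 4 2,2',4,4',6,6'-hexamethoxybiphenyl-3-carbaldehyde, via iminium salt 3 (not isolated)
Conditions: POCl3 (1.0 equiv), DMF, 0 °C to rt; then aq. NaOH, 0 °C
Reagents that add atoms: N,N-dimethylformamide CN(C)C=O; water O
Why: Vilsmeier–Haack formylation at one of four equivalent positions, each ortho/para to three methoxy groups; the reagent is limiting and the cationic iminium group of 3 damps the second ring, so monoformylation should dominate and unreacted 2 can be recycled.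

**Step 3**
Reactants: 4 2,2',4,4',6,6'-hexamethoxybiphenyl-3-carbaldehyde
Product: 6 2,2',4,4',6,6'-hexamethoxybiphenyl-3-ol, via aryl formate 5 (not isolated)
Conditions: mCPBA (1.2 equiv), CH2Cl2, 0 °C to rt; aq. Na2S2O3/NaHCO3 wash; crude 5, K2CO3 (cat.), MeOH, rt
Reagents that add atoms: mCPBA O=C(OO)c1cccc(Cl)c1
Why: Baeyer–Villiger (Dakin-type) oxidation in which the very electron-rich aryl group migrates in preference to hydride, followed by base-catalysed methanolysis of the formate.

**Step 4**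
Reactants: 6 2,2',4,4',6,6'-hexamethoxybiphenyl-3-ol; 7 bromoacetaldehyde diethyl acetal
Product: 8 3-(2,2-diethoxyethoxy)-2,2',4,4',6,6'-hexamethoxybiphenyl
Conditions: K2CO3, DMF, 110 °C
Reagents that add atoms: none
Why: Williamson ether synthesis, an SN2 reaction at a primary carbon that tolerates the two methoxy groups flanking the phenoxide, so the hindered oxygen is attached without any aryl–oxygen coupling.

**Step 5**
Reactants: 8 3-(2,2-diethoxyethoxy)-2,2',4,4',6,6'-hexamethoxybiphenyl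
Product: 9 2-[(2,2',4,4',6,6'-hexamethoxybiphenyl-3-yl)oxy]acetaldehyde
Conditions: 1 M aq. HCl, THF, 50 °C; used crude
Reagents that add atoms: water O
Why: Acid-catalysed acetal hydrolysis; both positions ortho to the ether oxygen carry methoxy groups, so the usual acid-induced cyclisation of aryloxyacetaldehydes to benzofurans is blocked, and aryl methyl ethers are inert.

**Step 6**
Reactants: 9 2-[(2,2',4,4',6,6'-hexamethoxybiphenyl-3-yl)oxy]acetaldehyde
Product: 10 (Z)-3-(dimethylamino)-2-[(2,2',4,4',6,6'-hexamethoxybiphenyl-3-yl)oxy]prop-2-enal (NMe2 trans to CHO)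
Conditions: t-BuOCH(NMe2)2 (1.5 equiv), toluene, 80 °C
Reagents that add atoms: Bredereck's reagent (tert-butoxybis(dimethylamino)methane) CC(C)(C)OC(N(C)C)N(C)C
Why: Aminomethylenation of an activated methylene, in which released tert-butoxide deprotonates the CH2 between CHO and OAr, the enolate adds to the formamidinium ion, and loss of dimethylamine gives the push-pull enaminal as its more stable isomer with NMe2 trans to CHO.

**Step 7**
Reactants: 10 (Z)-3-(dimethylamino)-2-[(2,2',4,4',6,6'-hexamethoxybiphenyl-3-yl)oxy]prop-2-enal; 11 1,3-dimethoxyacetone (3 equiv)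
Product: 13 4-[(2,2',4,4',6,6'-hexamethoxybiphenyl-3-yl)oxy]-2,6-dimethoxyphenol (C–D–E arm phenol), via dienaminone 12 (not isolated)
Conditions: KOt-Bu (4 equiv), THF/t-BuOH, Ar, 0 °C to reflux; then 1 M HCl to pH 5
Reagents that add atoms: none
Why: The potassium enolate of 11 attacks the formyl carbon of 10 through one methoxy-bearing alpha carbon, and E1cB dehydration gives the push-pull dienaminone 12, which sets the C2–C3 bond. Deprotonation at the remaining alpha carbon is followed by attack on the dimethylamino-bearing terminus to make C5–C6 and close ring C, a 6-endo-trig closure at the electrophile (enolendo at the nucleophile) that can equally be read as a 6π electrocyclisation of the 1-oxidohexatriene; expulsion of dimethylamine and tautomerisation to the phenoxide make it irreversible. The closest known reaction type is the base-mediated [3+3] phenol synthesis from ketones with two alpha-methylene groups and 2-substituted malonaldehyde equivalents (sodium nitromalonaldehyde, 2-substituted 3-aminoacroleins, vinamidinium salts), together with the [3+3] route to diaryl ethers from 2-aryloxy 1,3-dielectrophiles. Closure needs C1 and C4 cis on the new C2=C3 bond, and the low rotation barrier of the push-pull diene should let the first-formed isomer equilibrate at reflux. No stereocentre is formed and regiochemistry cannot go wrong, because the two alpha carbons of 11 are equivalent and both termini of 10 end as ring CH. Cross-condensation should win over self-condensation because 10 cannot enolise, 11 is in excess with a reversible self-aldol, and aromatisation drains the equilibrium; the aryloxy group sits on the central carbon, a node of the acceptor LUMO, so it acts only inductively and does not deactivate the termini.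

**Step 8**
Reactants: 13 4-[(2,2',4,4',6,6'-hexamethoxybiphenyl-3-yl)oxy]-2,6-dimethoxyphenol (2.2 equiv); 14 2,6-difluoro-4-methoxybenzaldehyde
Product: 16 2,6-bis{4-[(2,2',4,4',6,6'-hexamethoxybiphenyl-3-yl)oxy]-2,6-dimethoxyphenoxy}-4-methoxybenzaldehyde, via monofluoride 15 (not isolated)
Conditions: Cs2CO3 (3 equiv), DMSO, Ar, 100 °C
Reagents that add atoms: none
Why: Twofold SNAr (addition–elimination) in which each fluoride is ortho to the formyl group that stabilises the Meisenheimer complex, while the C4 methoxy group and the first aryloxy group are meta to the reacting carbon and feed no electron density into it.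

**Step 9**
Reactants: 16 2,6-bis{4-[(2,2',4,4',6,6'-hexamethoxybiphenyl-3-yl)oxy]-2,6-dimethoxyphenoxy}-4-methoxybenzaldehyde
Product: 18 2,6-bis{4-[(2,2',4,4',6,6'-hexamethoxybiphenyl-3-yl)oxy]-2,6-dimethoxyphenoxy}-4-methoxyphenol, via formate 17 (not isolated)
Conditions: mCPBA (1.2 equiv), CH2Cl2, 0 °C to rt; aq. Na2S2O3/NaHCO3 wash; crude 17, K2CO3 (cat.), MeOH/THF, rt
Reagents that add atoms: mCPBA O=C(OO)c1cccc(Cl)c1
Why: Baeyer–Villiger (Dakin-type) oxidation in which the ortho,ortho,para-trioxygenated ring B migrates readily to oxygen, followed by methanolysis of the formate; limiting the peracid protects the other electron-rich rings.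

**Step 10**
Reactants: 19 3,5-dimethoxyphenol
Product: 20 2-bromo-3,5-dimethoxyphenol
Conditions: NBS (1.0 equiv), i-Pr2NH (cat.), CH2Cl2, −78 °C to 0 °C
Reagents that add atoms: N-bromosuccinimide O=C1CCC(=O)N1Br
Why: Electrophilic aromatic bromination; amine-catalysed NBS bromination is directed ortho to the free OH and C4 between the two methoxy groups is more crowded, so the 2-bromo isomer should prevail.

**Step 11**
Reactants: 20 2-bromo-3,5-dimethoxyphenol
Product: 23 3,5-dimethoxy-2-(trimethylsilyl)phenyl trifluoromethanesulfonate, via silyl ether 21 (not isolated), via lithium phenoxide 22 (not isolated)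
Conditions: HMDS, THF, reflux, evaporate; n-BuLi, THF, −78 °C; Tf2O, −78 °C to rt
Reagents that add atoms: hexamethyldisilazane C[Si](C)(C)N[Si](C)(C)C; triflic anhydride O=S(=O)(OS(=O)(=O)C(F)(F)F)C(F)(F)F
Why: O-silylation, bromine–lithium exchange, anionic 1,3-O-to-C silyl shift (retro-Brook rearrangement) and O-triflation, which is the standard sequence to ortho-silylaryl triflates.

**Step 12**
Reactants: 18 2,6-bis{4-[(2,2',4,4',6,6'-hexamethoxybiphenyl-3-yl)oxy]-2,6-dimethoxyphenoxy}-4-methoxyphenol; 23 3,5-dimethoxy-2-(trimethylsilyl)phenyl trifluoromethanesulfonate (1.5 equiv)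
Product: 25 2-(3,5-dimethoxyphenoxy)-5-methoxy-1,3-bis{4-[(2,2',4,4',6,6'-hexamethoxybiphenyl-3-yl)oxy]-2,6-dimethoxyphenoxy}benzene, via 3,5-dimethoxybenzyne 24 (not isolated)
Conditions: CsF (3 equiv), MeCN/THF, rt to 40 °C
Reagents that add atoms: none
Why: Fluoride-induced 1,2-elimination gives aryne 24, and aryne O-arylation of the phenoxide occurs at the aryne carbon remote from the adjacent methoxy group (distortion and inductive control, as for 3-alkoxyarynes in general), which places the new oxygen meta to both methoxy groups; the small, very reactive aryne tolerates the doubly ortho-substituted phenoxide.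

**Step 13**
Reactants: 25 2-(3,5-dimethoxyphenoxy)-5-methoxy-1,3-bis{4-[(2,2',4,4',6,6'-hexamethoxybiphenyl-3-yl)oxy]-2,6-dimethoxyphenoxy}benzene
Product: 27 CNP0227063.0 4-(3,5-dihydroxyphenoxy)-3,5-bis{4-[(2,2',4,4',6,6'-hexahydroxybiphenyl-3-yl)oxy]-2,6-dihydroxyphenoxy}phenol, via dibromoboryl ether 26 (not isolated)
Conditions: BBr3 (at least 2 equiv per OMe), CH2Cl2, Ar, −78 °C to rt; degassed H2O, 0 °C; Sephadex LH-20 under Ar
Reagents that add atoms: none
Why: Lewis-acid aryl methyl ether cleavage, in which BBr3 binds each methoxy oxygen and bromide removes the methyl group by SN2; the diaryl ether and biaryl bonds offer no sp3 carbon and persist, and hydrolysis frees the nineteen phenols.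

**Compound list**
1 | 1,3,5-trimethoxybenzene | COc1cc(OC)cc(OC)c1 | starting material
2 | 2,2',4,4',6,6'-hexamethoxybiphenyl | COc1cc(OC)c(-c2c(OC)cc(OC)cc2OC)c(OC)c1 | intermediate
3 | [(2,2',4,4',6,6'-hexamethoxybiphenyl-3-yl)methylidene]dimethylammonium dichlorophosphate | C[N+](C)=Cc1c(OC)cc(OC)c(-c2c(OC)cc(OC)cc2OC)c1OC.[O-]P(=O)(Cl)Cl | intermediate
4 | 2,2',4,4',6,6'-hexamethoxybiphenyl-3-carbaldehyde | O=Cc1c(OC)cc(OC)c(-c2c(OC)cc(OC)cc2OC)c1OC | intermediate
5 | 2,2',4,4',6,6'-hexamethoxybiphenyl-3-yl formate | O=COc1c(OC)cc(OC)c(-c2c(OC)cc(OC)cc2OC)c1OC | intermediate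
6 | 2,2',4,4',6,6'-hexamethoxybiphenyl-3-ol (D–E phenol) | Oc1c(OC)cc(OC)c(-c2c(OC)cc(OC)cc2OC)c1OC | intermediate
7 | bromoacetaldehyde diethyl acetal | CCOC(CBr)OCC | starting material
8 | 3-(2,2-diethoxyethoxy)-2,2',4,4',6,6'-hexamethoxybiphenyl | CCOC(COc1c(OC)cc(OC)c(-c2c(OC)cc(OC)cc2OC)c1OC)OCC | intermediate
9 | 2-[(2,2',4,4',6,6'-hexamethoxybiphenyl-3-yl)oxy]acetaldehyde | O=CCOc1c(OC)cc(OC)c(-c2c(OC)cc(OC)cc2OC)c1OC | intermediate
10 | (Z)-3-(dimethylamino)-2-[(2,2',4,4',6,6'-hexamethoxybiphenyl-3-yl)oxy]prop-2-enal | CN(C)/C=C(/C=O)Oc1c(OC)cc(OC)c(-c2c(OC)cc(OC)cc2OC)c1OC | intermediate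
11 | 1,3-dimethoxyacetone | COCC(=O)COC | starting material
12 | 6-(dimethylamino)-5-[(2,2',4,4',6,6'-hexamethoxybiphenyl-3-yl)oxy]-1,3-dimethoxyhexa-3,5-dien-2-one (C=C geometries labile, not specified) | COCC(=O)C(OC)=CC(=CN(C)C)Oc1c(OC)cc(OC)c(-c2c(OC)cc(OC)cc2OC)c1OC | intermediate
13 | 4-[(2,2',4,4',6,6'-hexamethoxybiphenyl-3-yl)oxy]-2,6-dimethoxyphenol (C–D–E arm phenol) | Oc1c(OC)cc(Oc2c(OC)cc(OC)c(-c3c(OC)cc(OC)cc3OC)c2OC)cc1OC | intermediate
14 | 2,6-difluoro-4-methoxybenzaldehyde | COc1cc(F)c(C=O)c(F)c1 | starting material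
15 | 2-fluoro-6-{4-[(2,2',4,4',6,6'-hexamethoxybiphenyl-3-yl)oxy]-2,6-dimethoxyphenoxy}-4-methoxybenzaldehyde | COc1cc(F)c(C=O)c(Oc2c(OC)cc(Oc3c(OC)cc(OC)c(-c4c(OC)cc(OC)cc4OC)c3OC)cc2OC)c1 | intermediate
16 | 2,6-bis{4-[(2,2',4,4',6,6'-hexamethoxybiphenyl-3-yl)oxy]-2,6-dimethoxyphenoxy}-4-methoxybenzaldehyde | COc1cc(Oc2c(OC)cc(Oc3c(OC)cc(OC)c(-c4c(OC)cc(OC)cc4OC)c3OC)cc2OC)c(C=O)c(Oc2c(OC)cc(Oc3c(OC)cc(OC)c(-c4c(OC)cc(OC)cc4OC)c3OC)cc2OC)c1 | intermediate
17 | 2,6-bis{4-[(2,2',4,4',6,6'-hexamethoxybiphenyl-3-yl)oxy]-2,6-dimethoxyphenoxy}-4-methoxyphenyl formate | COc1cc(Oc2c(OC)cc(Oc3c(OC)cc(OC)c(-c4c(OC)cc(OC)cc4OC)c3OC)cc2OC)c(OC=O)c(Oc2c(OC)cc(Oc3c(OC)cc(OC)c(-c4c(OC)cc(OC)cc4OC)c3OC)cc2OC)c1 | intermediate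
18 | 2,6-bis{4-[(2,2',4,4',6,6'-hexamethoxybiphenyl-3-yl)oxy]-2,6-dimethoxyphenoxy}-4-methoxyphenol (ring B phenol) | COc1cc(Oc2c(OC)cc(Oc3c(OC)cc(OC)c(-c4c(OC)cc(OC)cc4OC)c3OC)cc2OC)c(O)c(Oc2c(OC)cc(Oc3c(OC)cc(OC)c(-c4c(OC)cc(OC)cc4OC)c3OC)cc2OC)c1 | intermediate
19 | 3,5-dimethoxyphenol | COc1cc(O)cc(OC)c1 | starting material
20 | 2-bromo-3,5-dimethoxyphenol | COc1cc(O)c(Br)c(OC)c1 | intermediate
21 | (2-bromo-3,5-dimethoxyphenoxy)trimethylsilane | COc1cc(O[Si](C)(C)C)c(Br)c(OC)c1 | intermediate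
22 | lithium 3,5-dimethoxy-2-(trimethylsilyl)phenoxide | COc1cc([O-])c([Si](C)(C)C)c(OC)c1.[Li+] | intermediate
23 | 3,5-dimethoxy-2-(trimethylsilyl)phenyl trifluoromethanesulfonate | COc1cc(OS(=O)(=O)C(F)(F)F)c([Si](C)(C)C)c(OC)c1 | intermediate
24 | 3,5-dimethoxybenzyne (1,2-didehydro-3,5-dimethoxybenzene) | COC1=CC(OC)=CC#C1 | intermediate
25 | 2-(3,5-dimethoxyphenoxy)-5-methoxy-1,3-bis{4-[(2,2',4,4',6,6'-hexamethoxybiphenyl-3-yl)oxy]-2,6-dimethoxyphenoxy}benzene (nonadecamethyl ether of the target) | COc1cc(OC)cc(Oc2c(Oc3c(OC)cc(Oc4c(OC)cc(OC)c(-c5c(OC)cc(OC)cc5OC)c4OC)cc3OC)cc(OC)cc2Oc2c(OC)cc(Oc3c(OC)cc(OC)c(-c4c(OC)cc(OC)cc4OC)c3OC)cc2OC)c1 | intermediate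
26 | nonadecakis(dibromoboryl) ether of the target (idealised formula of the boron aryloxides before hydrolysis) | BrB(Br)Oc1cc(OB(Br)Br)cc(Oc2c(Oc3c(OB(Br)Br)cc(Oc4c(OB(Br)Br)cc(OB(Br)Br)c(-c5c(OB(Br)Br)cc(OB(Br)Br)cc5OB(Br)Br)c4OB(Br)Br)cc3OB(Br)Br)cc(OB(Br)Br)cc2Oc2c(OB(Br)Br)cc(Oc3c(OB(Br)Br)cc(OB(Br)Br)c(-c4c(OB(Br)Br)cc(OB(Br)Br)cc4OB(Br)Br)c3OB(Br)Br)cc2OB(Br)Br)c1 | intermediate
27 | CNP0227063.0, 4-(3,5-dihydroxyphenoxy)-3,5-bis{4-[(2,2',4,4',6,6'-hexahydroxybiphenyl-3-yl)oxy]-2,6-dihydroxyphenoxy}phenol | Oc1cc(O)cc(Oc2c(Oc3c(O)cc(Oc4c(O)cc(O)c(-c5c(O)cc(O)cc5O)c4O)cc3O)cc(O)cc2Oc2c(O)cc(Oc3c(O)cc(O)c(-c4c(O)cc(O)cc4O)c3O)cc2O)c1 | target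

**Totals**
Total step count: 13
Longest linear sequence: 11 (steps 1–9, 12, 13)

**Steps most likely to fail**

**Step 7.**
- Risk: the vinylogous formamide carbonyl of 10 may be too weak an electrophile, so self-aldolisation and decay of the ketone enolate could outrun cross-condensation. The open dienaminone could also stall before ring closure.
- Fallback: it sets out from 6 and comes back at 13, and makes the C–O bond by copper catalysis instead of building the ring.
  - Commercial 4-bromo-2,6-dimethoxyphenol is benzylated (BnBr, K2CO3, acetone, reflux) to 2-(benzyloxy)-5-bromo-1,3-dimethoxybenzene F1.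
  - Ullmann-type coupling of 6 with F1 (CuI, picolinic acid, K3PO4, DMSO, 100 °C), a ligand system suited to ortho-disubstituted phenols, should give 3-[4-(benzyloxy)-3,5-dimethoxyphenoxy]-2,2',4,4',6,6'-hexamethoxybiphenyl F2.
  - Hydrogenolysis (H2, Pd/C, EtOAc) then frees 13.

**Step 8.**
- Risk: the second fluoride displacement may stall, because the first bulky aryloxy group twists the formyl group out of conjugation and crowds the remaining C–F carbon. Prolonged heating in base would then erode the aldehyde and the air-sensitive phenoxide.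
- Fallback: it sets out from 13, comes back at 18 and replaces steps 8 and 9, using a nitro group as a stronger activator.
  - 13 (2 equiv) and commercial 1,3-difluoro-5-methoxy-2-nitrobenzene (K2CO3, DMF, 60 °C) should give 5-methoxy-2-nitro-1,3-bis{4-[(2,2',4,4',6,6'-hexamethoxybiphenyl-3-yl)oxy]-2,6-dimethoxyphenoxy}benzene F3.
  - Hydrogenation (H2, Pd/C, EtOAc/EtOH) gives the corresponding 4-methoxy-2,6-bis(aryloxy)aniline F4.
  - Sandmeyer-type borylation (t-BuONO, B2pin2, MeCN, rt) gives the aryl pinacol boronate F5.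
  - Oxidation (H2O2, NaOH, THF/H2O, 0 °C) delivers 18.

**Step 13.**
- Risk: cleavage of nineteen methyl ethers may stay incomplete as partly cleaved boron aryloxides precipitate. The free polyphenol may also degrade by oxidation during isolation from closely related partial ethers.
- Fallback: it sets out from 25 and comes back at 27, changing both the cleavage mechanism and the way the product is isolated.
  - Hard-acid/soft-nucleophile demethylation (AlCl3, EtSH, CH2Cl2, 0 °C to rt) is carried out first.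
  - The crude product is acetylated directly (Ac2O, pyridine) to the nonadecaacetate of the target F6. This compound is stable, can be chromatographed on silica, and can be separated from under-cleaved material.
  - Acid-catalysed transesterification (HCl from AcCl, MeOH, Ar, 40 °C) and evaporation release 27.

**Further compounds**
F1 | step 7 | 2-(benzyloxy)-5-bromo-1,3-dimethoxybenzene | COc1cc(Br)cc(OC)c1OCc1ccccc1
F2 | step 7 | 3-[4-(benzyloxy)-3,5-dimethoxyphenoxy]-2,2',4,4',6,6'-hexamethoxybiphenyl | COc1cc(Oc2c(OC)cc(OC)c(-c3c(OC)cc(OC)cc3OC)c2OC)cc(OC)c1OCc1ccccc1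
F3 | step 8 | 5-methoxy-2-nitro-1,3-bis{4-[(2,2',4,4',6,6'-hexamethoxybiphenyl-3-yl)oxy]-2,6-dimethoxyphenoxy}benzene | COc1cc(Oc2c(OC)cc(Oc3c(OC)cc(OC)c(-c4c(OC)cc(OC)cc4OC)c3OC)cc2OC)c([N+](=O)[O-])c(Oc2c(OC)cc(Oc3c(OC)cc(OC)c(-c4c(OC)cc(OC)cc4OC)c3OC)cc2OC)c1
F4 | step 8 | 4-methoxy-2,6-bis{4-[(2,2',4,4',6,6'-hexamethoxybiphenyl-3-yl)oxy]-2,6-dimethoxyphenoxy}aniline | COc1cc(Oc2c(OC)cc(Oc3c(OC)cc(OC)c(-c4c(OC)cc(OC)cc4OC)c3OC)cc2OC)c(N)c(Oc2c(OC)cc(Oc3c(OC)cc(OC)c(-c4c(OC)cc(OC)cc4OC)c3OC)cc2OC)c1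
F5 | step 8 | 2-(4-methoxy-2,6-bis{4-[(2,2',4,4',6,6'-hexamethoxybiphenyl-3-yl)oxy]-2,6-dimethoxyphenoxy}phenyl)-4,4,5,5-tetramethyl-1,3,2-dioxaborolane | COc1cc(Oc2c(OC)cc(Oc3c(OC)cc(OC)c(-c4c(OC)cc(OC)cc4OC)c3OC)cc2OC)c(B2OC(C)(C)C(C)(C)O2)c(Oc2c(OC)cc(Oc3c(OC)cc(OC)c(-c4c(OC)cc(OC)cc4OC)c3OC)cc2OC)c1
F6 | step 13 | nonadecaacetate of the target | CC(=O)Oc1cc(OC(C)=O)cc(Oc2c(Oc3c(OC(C)=O)cc(Oc4c(OC(C)=O)cc(OC(C)=O)c(-c5c(OC(C)=O)cc(OC(C)=O)cc5OC(C)=O)c4OC(C)=O)cc3OC(C)=O)cc(OC(C)=O)cc2Oc2c(OC(C)=O)cc(Oc3c(OC(C)=O)cc(OC(C)=O)c(-c4c(OC(C)=O)cc(OC(C)=O)cc4OC(C)=O)c3OC(C)=O)cc2OC(C)=O)c1
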